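The route rests on cutting ring C at the C4–C4a bond: a 3-aryloxy-2,3-diarylpropanoic acid is closed onto ring A by intramolecular Friedel–Crafts acylation. The step exploits the phloroglucinol pattern of ring A: in the 3,5-bis(benzyloxy)phenoxy ether the two carbons ortho to O1 (the future C4a and C8) are equivalent, so one operation forms ring C and can only give the 5,7-dioxygenated chromanone, with C2 and C3 already in place. The precursor is the (2S,3R) acid bearing the ring-A ether and a 4-benzyloxyphenyl group at C3 and a 2-benzyloxy-5-bromophenyl group at C2, built by an Evans syn-aldol and one Mitsunobu inversion at the alcohol oxidation level. Heck coupling and global debenzylation finish.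

Key step: step 9

Remark: rings A, B and C are the flavanone rings, ring D is the aryl ring on C3 and ring E the 2,4-dihydroxyphenyl ring of the enone; the target is the 2,3-trans (2R,3S) isomer.

Step 1
Reactants: 1 (5-bromo-2-hydroxyphenyl)acetic acid
Product: 3 [2-(benzyloxy)-5-bromophenyl]acetic acid, via benzyl ester 2 (not isolated)
Conditions: BnBr, K2CO3, DMF, 60 °C; then NaOH, MeOH–H2O, 60 °C; HCl work-up
Reagents that add atoms: benzyl bromide, BrCc1ccccc1; sodium hydroxide, [Na+].[OH-]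
Why: Williamson benzylation of both the phenoxide and the carboxylate followed by saponification of the benzyl ester in the same pot leaves only the aryl benzyl ether, which protects the ring-D phenol until the last step.

Step 2
Reactants: 3 [2-(benzyloxy)-5-bromophenyl]acetic acid; 4 (4S)-4-benzyl-1,3-oxazolidin-2-one
Product: 6 (4S)-4-benzyl-3-{[2-(benzyloxy)-5-bromophenyl]acetyl}-1,3-oxazolidin-2-one, via mixed pivalic anhydride 5 (not isolated)
Conditions: t-BuCOCl, Et3N, THF, −20 °C; then 4, LiCl, −20 °C → rt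
Reagents that add atoms: none
Why: N-acylation of the Evans auxiliary through the mixed pivalic anhydride with LiCl activation needs no strong base, which the acidic CH2 of an arylacetyl unit would not tolerate cleanly.

Step 3
Reactants: 6 (4S)-4-benzyl-3-{[2-(benzyloxy)-5-bromophenyl]acetyl}-1,3-oxazolidin-2-one; 7 4-(benzyloxy)benzaldehyde
Product: 9 (4S)-4-benzyl-3-{(2S,3S)-3-[4-(benzyloxy)phenyl]-2-[2-(benzyloxy)-5-bromophenyl]-3-hydroxypropanoyl}-1,3-oxazolidin-2-one, via boron enolate 8 (not isolated)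
Conditions: n-Bu2BOTf, i-Pr2NEt, CH2Cl2, −78 → 0 °C; 7, −78 → 0 °C; pH 7 buffer, MeOH, H2O2, 0 °C
Reagents that add atoms: none
Why: In this Evans syn-aldol reaction the Z-boron enolate adds to the aldehyde through a closed chair transition state on the enolate face away from the benzyl group of the auxiliary, which should set both new centres as (2S,3S) with the syn relationship.

Step 4
Reactants: 9 (4S)-4-benzyl-3-{(2S,3S)-3-[4-(benzyloxy)phenyl]-2-[2-(benzyloxy)-5-bromophenyl]-3-hydroxypropanoyl}-1,3-oxazolidin-2-one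
Product: 10 (1S,2R)-1-[4-(benzyloxy)phenyl]-2-[2-(benzyloxy)-5-bromophenyl]propane-1,3-diol
Conditions: LiBH4, MeOH, THF, 0 °C
Reagents that add atoms: none
Why: Reductive cleavage of the N-acyl oxazolidinone with LiBH4 gives the 1,3-diol and returns the auxiliary, and removing the carbonyl here takes away the acidic α-hydrogen so that the coming Mitsunobu step cannot divert into β-elimination.

Step 5
Reactants: 10 (1S,2R)-1-[4-(benzyloxy)phenyl]-2-[2-(benzyloxy)-5-bromophenyl]propane-1,3-diol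
Product: 11 (1S,2R)-1-[4-(benzyloxy)phenyl]-2-[2-(benzyloxy)-5-bromophenyl]-3-{[tert-butyl(dimethyl)silyl]oxy}propan-1-ol
Conditions: TBSCl, imidazole, CH2Cl2, 0 °C
Reagents that add atoms: tert-butyl(chloro)dimethylsilane, CC(C)(C)[Si](C)(C)Cl
Why: Silyl ether formation is selective for the unhindered primary hydroxyl over the crowded secondary benzylic one, so only the carbinol that is to be inverted stays free.

Step 6
Reactants: 11 (1S,2R)-1-[4-(benzyloxy)phenyl]-2-[2-(benzyloxy)-5-bromophenyl]-3-{[tert-butyl(dimethyl)silyl]oxy}propan-1-ol; 12 3,5-bis(benzyloxy)phenol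
Product: 13 {[(2R,3R)-3-[3,5-bis(benzyloxy)phenoxy]-3-[4-(benzyloxy)phenyl]-2-[2-(benzyloxy)-5-bromophenyl]propyl]oxy}(tert-butyl)dimethylsilane
Conditions: PPh3, DIAD, toluene, 0 °C → rt
Reagents that add atoms: none
Why: In this Mitsunobu etherification the phenoxide displaces the oxyphosphonium group by an SN2 reaction, which inverts the benzylic carbinol carbon (S to R) and turns the syn aldol relationship into the anti relationship of a 2,3-trans chromanone, while the neighbouring centre is untouched.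

Step 7
Reactants: 13 {[(2R,3R)-3-[3,5-bis(benzyloxy)phenoxy]-3-[4-(benzyloxy)phenyl]-2-[2-(benzyloxy)-5-bromophenyl]propyl]oxy}(tert-butyl)dimethylsilane
Product: 14 (2R,3R)-3-[3,5-bis(benzyloxy)phenoxy]-3-[4-(benzyloxy)phenyl]-2-[2-(benzyloxy)-5-bromophenyl]propan-1-ol
Conditions: TBAF, THF, 0 °C → rt
Reagents that add atoms: none
Why: Fluoride-mediated desilylation cleaves only the Si–O bond, and with no carbonyl in the molecule the basic fluoride cannot cause β-elimination of the aryloxide.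

Step 8
Reactants: 14 (2R,3R)-3-[3,5-bis(benzyloxy)phenoxy]-3-[4-(benzyloxy)phenyl]-2-[2-(benzyloxy)-5-bromophenyl]propan-1-ol
Product: 16 (2S,3R)-3-[3,5-bis(benzyloxy)phenoxy]-3-[4-(benzyloxy)phenyl]-2-[2-(benzyloxy)-5-bromophenyl]propanoic acid, via aldehyde 15 (not isolated)
Conditions: TEMPO (cat.), PhI(OAc)2, CH2Cl2–H2O, 0 °C → rt
Reagents that add atoms: water, O
Why: TEMPO-catalysed oxidation with PhI(OAc)2 as terminal oxidant takes the primary alcohol through the aldehyde hydrate to the acid without base, chlorinating oxidants or strong acid, so the α-aryl centre, the β-aryloxy group and the electron-rich ring A should survive.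

Step 9
Reactants: 16 (2S,3R)-3-[3,5-bis(benzyloxy)phenoxy]-3-[4-(benzyloxy)phenyl]-2-[2-(benzyloxy)-5-bromophenyl]propanoic acid
Product: 18 (2R,3S)-5,7-bis(benzyloxy)-2-[4-(benzyloxy)phenyl]-3-[2-(benzyloxy)-5-bromophenyl]-2,3-dihydro-4H-chromen-4-one, via mixed trifluoroacetic anhydride 17 (not isolated)
Conditions: (CF3CO)2O, CH2Cl2, −20 → 0 °C
Reagents that add atoms: none
Why: The anhydride converts the acid into the mixed trifluoroacetic anhydride 17, and the ring-A carbon ortho to the ether oxygen attacks its aryl-substituted acyl carbon; loss of trifluoroacetate and of a proton from the arenium ion gives the aryl ketone, that is the C4–C4a bond. The closest known reaction type is the intramolecular Friedel–Crafts acylation of 3-aryloxypropanoic acids to chroman-4-ones. Ring C closes in a six-membered exo-trig mode at the acyl carbon by electrophilic aromatic substitution. No stereocentre is created: C2 and C3 come unchanged from 16, and acid-mediated enolisation at C3 could only converge on the more stable 2,3-trans isomer. Regioselectivity needs no control because the two ortho carbons of the 3,5-bis(benzyloxy)phenoxy ring are equivalent and either gives the 5,7-pattern. The selectivity that is needed is chemoselectivity, acylation before the para-benzyloxybenzylic C–O bond ionises: ring A, activated by three oxygen donors, should react at or below 0 °C without a Lewis acid, whereas ring B could only close a five-membered ring at a carbon meta to its ether oxygen and ring D a four-membered one.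

Step 10
Reactants: 19 1-(2,4-dihydroxyphenyl)ethan-1-one
Product: 20 1-[2,4-bis(benzyloxy)phenyl]ethan-1-one
Conditions: BnBr, K2CO3, KI (cat.), DMF, 80 °C
Reagents that add atoms: benzyl bromide, BrCc1ccccc1
Why: Williamson ether synthesis, run in hot DMF with iodide catalysis because the hydroxyl ortho to the acetyl group is hydrogen-bonded and slow to alkylate.

Step 11
Reactants: 20 1-[2,4-bis(benzyloxy)phenyl]ethan-1-one
Product: 22 1-[2,4-bis(benzyloxy)phenyl]prop-2-en-1-one, via Mannich base 21 (not isolated)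
Conditions: (CH2O)n, i-Pr2NH·CF3CO2H, CF3CO2H (cat.), THF, reflux
Reagents that add atoms: paraformaldehyde (source of formaldehyde), C=O
Why: A Mannich reaction followed in the same pot by β-elimination of the secondary amine (α-methylenation of a methyl ketone) should give the aryl vinyl ketone, which is used at once because such enones polymerise on standing.

Step 12
Reactants: 18 (2R,3S)-5,7-bis(benzyloxy)-2-[4-(benzyloxy)phenyl]-3-[2-(benzyloxy)-5-bromophenyl]-2,3-dihydro-4H-chromen-4-one; 22 1-[2,4-bis(benzyloxy)phenyl]prop-2-en-1-one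
Product: 23 (2R,3S)-5,7-bis(benzyloxy)-2-[4-(benzyloxy)phenyl]-3-{2-(benzyloxy)-5-[(1E)-3-[2,4-bis(benzyloxy)phenyl]-3-oxoprop-1-en-1-yl]phenyl}-2,3-dihydro-4H-chromen-4-one
Conditions: Pd(P(t-Bu)3)2 (cat.), Cy2NMe, 1,4-dioxane, rt → 40 °C
Reagents that add atoms: none
Why: In this Mizoroki–Heck coupling, oxidative addition of the aryl bromide to zerovalent palladium, syn insertion of the vinyl ketone and syn β-hydride elimination give the E-enone, and the hindered amine at near room temperature is chosen so that C3 is not enolised and ring C cannot open by retro-oxa-Michael reaction.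

Step 13
Reactants: 23 (2R,3S)-5,7-bis(benzyloxy)-2-[4-(benzyloxy)phenyl]-3-{2-(benzyloxy)-5-[(1E)-3-[2,4-bis(benzyloxy)phenyl]-3-oxoprop-1-en-1-yl]phenyl}-2,3-dihydro-4H-chromen-4-one
Product: 24 (2R,3S)-3-{5-[(1E)-3-(2,4-dihydroxyphenyl)-3-oxoprop-1-en-1-yl]-2-hydroxyphenyl}-5,7-dihydroxy-2-(4-hydroxyphenyl)-2,3-dihydro-4H-chromen-4-one
Conditions: BCl3, C6HMe5, CH2Cl2, −78 → −40 °C; then MeOH
Reagents that add atoms: none
Why: Lewis-acid debenzylation in which BCl3 activates each ether oxygen and pentamethylbenzene traps the benzyl cation by Friedel–Crafts benzylation should free all six phenols without hydrogenation (which would reduce the enone) and without C-benzylation of the phenol rings, the low temperature protecting the C2–O1 bond and both stereocentres.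

Compound list
1 | (5-bromo-2-hydroxyphenyl)acetic acid | OC(=O)Cc1cc(Br)ccc1O | starting material
2 | benzyl [2-(benzyloxy)-5-bromophenyl]acetate | O=C(Cc1cc(Br)ccc1OCc1ccccc1)OCc1ccccc1 | intermediate
3 | [2-(benzyloxy)-5-bromophenyl]acetic acid | OC(=O)Cc1cc(Br)ccc1OCc1ccccc1 | intermediate
4 | (4S)-4-benzyl-1,3-oxazolidin-2-one | O=C1N[C@@H](Cc2ccccc2)CO1 | starting material
5 | [2-(benzyloxy)-5-bromophenyl]acetic 2,2-dimethylpropanoic anhydride | CC(C)(C)C(=O)OC(=O)Cc1cc(Br)ccc1OCc1ccccc1 | intermediate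
6 | (4S)-4-benzyl-3-{[2-(benzyloxy)-5-bromophenyl]acetyl}-1,3-oxazolidin-2-one | O=C(Cc1cc(Br)ccc1OCc1ccccc1)N1C(=O)OC[C@@H]1Cc1ccccc1 | intermediate
7 | 4-(benzyloxy)benzaldehyde | O=Cc1ccc(OCc2ccccc2)cc1 | starting material
8 | (4S)-4-benzyl-3-[(1Z)-2-[2-(benzyloxy)-5-bromophenyl]-1-[(dibutylboranyl)oxy]ethenyl]-1,3-oxazolidin-2-one | CCCCB(CCCC)O/C(=C\c1cc(Br)ccc1OCc1ccccc1)N1C(=O)OC[C@@H]1Cc1ccccc1 | intermediate
9 | (4S)-4-benzyl-3-{(2S,3S)-3-[4-(benzyloxy)phenyl]-2-[2-(benzyloxy)-5-bromophenyl]-3-hydroxypropanoyl}-1,3-oxazolidin-2-one | Brc1ccc(OCc2ccccc2)c([C@@H]([C@H](O)c2ccc(OCc3ccccc3)cc2)C(=O)N2C(=O)OC[C@@H]2Cc2ccccc2)c1 | intermediate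
10 | (1S,2R)-1-[4-(benzyloxy)phenyl]-2-[2-(benzyloxy)-5-bromophenyl]propane-1,3-diol | Brc1ccc(OCc2ccccc2)c([C@@H]([C@H](O)c2ccc(OCc3ccccc3)cc2)CO)c1 | intermediate
11 | (1S,2R)-1-[4-(benzyloxy)phenyl]-2-[2-(benzyloxy)-5-bromophenyl]-3-{[tert-butyl(dimethyl)silyl]oxy}propan-1-ol | Brc1ccc(OCc2ccccc2)c([C@@H]([C@H](O)c2ccc(OCc3ccccc3)cc2)CO[Si](C)(C)C(C)(C)C)c1 | intermediate
12 | 3,5-bis(benzyloxy)phenol | Oc1cc(OCc2ccccc2)cc(OCc2ccccc2)c1 | starting material
13 | {[(2R,3R)-3-[3,5-bis(benzyloxy)phenoxy]-3-[4-(benzyloxy)phenyl]-2-[2-(benzyloxy)-5-bromophenyl]propyl]oxy}(tert-butyl)dimethylsilane | Brc1ccc(OCc2ccccc2)c([C@@H]([C@@H](Oc2cc(OCc3ccccc3)cc(OCc3ccccc3)c2)c2ccc(OCc3ccccc3)cc2)CO[Si](C)(C)C(C)(C)C)c1 | intermediate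
14 | (2R,3R)-3-[3,5-bis(benzyloxy)phenoxy]-3-[4-(benzyloxy)phenyl]-2-[2-(benzyloxy)-5-bromophenyl]propan-1-ol | Brc1ccc(OCc2ccccc2)c([C@@H]([C@@H](Oc2cc(OCc3ccccc3)cc(OCc3ccccc3)c2)c2ccc(OCc3ccccc3)cc2)CO)c1 | intermediate
15 | (2S,3R)-3-[3,5-bis(benzyloxy)phenoxy]-3-[4-(benzyloxy)phenyl]-2-[2-(benzyloxy)-5-bromophenyl]propanal | Brc1ccc(OCc2ccccc2)c([C@@H]([C@@H](Oc2cc(OCc3ccccc3)cc(OCc3ccccc3)c2)c2ccc(OCc3ccccc3)cc2)C=O)c1 | intermediate
16 | (2S,3R)-3-[3,5-bis(benzyloxy)phenoxy]-3-[4-(benzyloxy)phenyl]-2-[2-(benzyloxy)-5-bromophenyl]propanoic acid | Brc1ccc(OCc2ccccc2)c([C@@H]([C@@H](Oc2cc(OCc3ccccc3)cc(OCc3ccccc3)c2)c2ccc(OCc3ccccc3)cc2)C(=O)O)c1 | intermediate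
17 | (2S,3R)-3-[3,5-bis(benzyloxy)phenoxy]-3-[4-(benzyloxy)phenyl]-2-[2-(benzyloxy)-5-bromophenyl]propanoic trifluoroacetic anhydride | Brc1ccc(OCc2ccccc2)c([C@@H]([C@@H](Oc2cc(OCc3ccccc3)cc(OCc3ccccc3)c2)c2ccc(OCc3ccccc3)cc2)C(=O)OC(=O)C(F)(F)F)c1 | intermediate
18 | (2R,3S)-5,7-bis(benzyloxy)-2-[4-(benzyloxy)phenyl]-3-[2-(benzyloxy)-5-bromophenyl]-2,3-dihydro-4H-chromen-4-one | Brc1ccc(OCc2ccccc2)c([C@@H]2C(=O)c3c(OCc4ccccc4)cc(OCc4ccccc4)cc3O[C@H]2c2ccc(OCc3ccccc3)cc2)c1 | intermediate
19 | 1-(2,4-dihydroxyphenyl)ethan-1-one | CC(=O)c1ccc(O)cc1O | starting material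
20 | 1-[2,4-bis(benzyloxy)phenyl]ethan-1-one | CC(=O)c1ccc(OCc2ccccc2)cc1OCc1ccccc1 | intermediate
21 | 1-[2,4-bis(benzyloxy)phenyl]-3-[di(propan-2-yl)amino]propan-1-one (present as its trifluoroacetate salt) | CC(C)N(CCC(=O)c1ccc(OCc2ccccc2)cc1OCc1ccccc1)C(C)C | intermediate
22 | 1-[2,4-bis(benzyloxy)phenyl]prop-2-en-1-one | C=CC(=O)c1ccc(OCc2ccccc2)cc1OCc1ccccc1 | intermediate
23 | (2R,3S)-5,7-bis(benzyloxy)-2-[4-(benzyloxy)phenyl]-3-{2-(benzyloxy)-5-[(1E)-3-[2,4-bis(benzyloxy)phenyl]-3-oxoprop-1-en-1-yl]phenyl}-2,3-dihydro-4H-chromen-4-one | O=C(/C=C/c1ccc(OCc2ccccc2)c([C@@H]2C(=O)c3c(OCc4ccccc4)cc(OCc4ccccc4)cc3O[C@H]2c2ccc(OCc3ccccc3)cc2)c1)c1ccc(OCc2ccccc2)cc1OCc1ccccc1 | intermediate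
24 | (2R,3S)-3-{5-[(1E)-3-(2,4-dihydroxyphenyl)-3-oxoprop-1-en-1-yl]-2-hydroxyphenyl}-5,7-dihydroxy-2-(4-hydroxyphenyl)-2,3-dihydro-4H-chromen-4-one | O=C(/C=C/c1ccc(O)c([C@@H]2C(=O)c3c(O)cc(O)cc3O[C@H]2c2ccc(O)cc2)c1)c1ccc(O)cc1O | target

Total step count: 13
Longest linear sequence: 11 steps (steps 1–9, 12 and 13, from compound 1); the vinyl ketone branch is steps 10–11.

Steps most likely to fail

Step 9. The acid released during the acylation may ionise the para-benzyloxybenzylic C–O bond, which would scramble or cleave the ether carbon, or ring A may be trifluoroacetylated before it is acylated intramolecularly. The fallback closes ring C at O1–C2 instead, so that the benzylic aryl ether never meets acid. It sets out from 9: transamidation with AlMe3 and MeONHMe·HCl in CH2Cl2 should give (2S,3S)-3-[4-(benzyloxy)phenyl]-2-[2-(benzyloxy)-5-bromophenyl]-3-hydroxy-N-methoxy-N-methylpropanamide F1. Excess 2,4,6-tris(benzyloxy)phenyllithium, made from 1,3,5-tris(benzyloxy)benzene and n-BuLi in THF, is then added at −78 °C to give the ketone (2S,3S)-3-[4-(benzyloxy)phenyl]-2-[2-(benzyloxy)-5-bromophenyl]-3-hydroxy-1-[2,4,6-tris(benzyloxy)phenyl]propan-1-one F2, in which the C4–C4a bond already exists. MgBr2·OEt2 in toluene should remove one of the two benzyl ethers ortho to the ketone by chelation and give (2S,3S)-1-[2,4-bis(benzyloxy)-6-hydroxyphenyl]-3-[4-(benzyloxy)phenyl]-2-[2-(benzyloxy)-5-bromophenyl]-3-hydroxypropan-1-one F3. An intramolecular Mitsunobu reaction (PPh3, DIAD, THF, 0 °C) then displaces the benzylic hydroxyl with inversion, and the fallback comes back to the route at 18.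

Step 6. The oxyphosphonium group sits on a benzylic carbon activated by the para-benzyloxy group, so it may ionise before it is displaced and inversion would be incomplete; it may also eliminate to a stilbene, or substitution at the crowded carbinol may stall. The fallback makes the ether one stage earlier, on a substrate whose neighbouring acyl group disfavours a benzylic cation. It sets out from 9: Mitsunobu reaction with 12 (PPh3, DIAD, toluene, 0 °C) should give (4S)-4-benzyl-3-{(2S,3R)-3-[3,5-bis(benzyloxy)phenoxy]-3-[4-(benzyloxy)phenyl]-2-[2-(benzyloxy)-5-bromophenyl]propanoyl}-1,3-oxazolidin-2-one F4. Cleavage of the auxiliary with LiOH and H2O2 in THF–H2O at 0 °C then comes back to the route at 16, without steps 4, 5, 7 and 8. This shorter order is kept in reserve because the acidic α-hydrogen of 9 makes β-elimination a competing path.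

Step 12. The base may enolise C3, after which ring C can open by retro-oxa-Michael reaction and the C2 configuration is lost, or the aryl vinyl ketone may polymerise faster than it couples. The fallback is base-free and sets out from 18: Stille coupling with tributyl(vinyl)stannane (Pd(PPh3)4, toluene, 90 °C) should give (2R,3S)-5,7-bis(benzyloxy)-2-[4-(benzyloxy)phenyl]-3-[2-(benzyloxy)-5-ethenylphenyl]-2,3-dihydro-4H-chromen-4-one F5. Olefin cross-metathesis of this styrene with 22 (second-generation Hoveyda–Grubbs catalyst, CH2Cl2, 40 °C) should give the E-enone and comes back to the route at 23.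

Further compounds
F1 | step 9 | (2S,3S)-3-[4-(benzyloxy)phenyl]-2-[2-(benzyloxy)-5-bromophenyl]-3-hydroxy-N-methoxy-N-methylpropanamide | Brc1ccc(OCc2ccccc2)c([C@@H]([C@H](O)c2ccc(OCc3ccccc3)cc2)C(=O)N(C)OC)c1
F2 | step 9 | (2S,3S)-3-[4-(benzyloxy)phenyl]-2-[2-(benzyloxy)-5-bromophenyl]-3-hydroxy-1-[2,4,6-tris(benzyloxy)phenyl]propan-1-one | Brc1ccc(OCc2ccccc2)c([C@@H]([C@H](O)c2ccc(OCc3ccccc3)cc2)C(=O)c2c(OCc3ccccc3)cc(OCc3ccccc3)cc2OCc2ccccc2)c1
F3 | step 9 | (2S,3S)-1-[2,4-bis(benzyloxy)-6-hydroxyphenyl]-3-[4-(benzyloxy)phenyl]-2-[2-(benzyloxy)-5-bromophenyl]-3-hydroxypropan-1-one | Brc1ccc(OCc2ccccc2)c([C@@H]([C@H](O)c2ccc(OCc3ccccc3)cc2)C(=O)c2c(O)cc(OCc3ccccc3)cc2OCc2ccccc2)c1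
F4 | step 6 | (4S)-4-benzyl-3-{(2S,3R)-3-[3,5-bis(benzyloxy)phenoxy]-3-[4-(benzyloxy)phenyl]-2-[2-(benzyloxy)-5-bromophenyl]propanoyl}-1,3-oxazolidin-2-one | Brc1ccc(OCc2ccccc2)c([C@@H]([C@@H](Oc2cc(OCc3ccccc3)cc(OCc3ccccc3)c2)c2ccc(OCc3ccccc3)cc2)C(=O)N2C(=O)OC[C@@H]2Cc2ccccc2)c1
F5 | step 12 | (2R,3S)-5,7-bis(benzyloxy)-2-[4-(benzyloxy)phenyl]-3-[2-(benzyloxy)-5-ethenylphenyl]-2,3-dihydro-4H-chromen-4-one | C=Cc1ccc(OCc2ccccc2)c([C@@H]2C(=O)c3c(OCc4ccccc4)cc(OCc4ccccc4)cc3O[C@H]2c2ccc(OCc3ccccc3)cc2)c1
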